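**Plan**

1. Retrosynthesis first removes the C8 formyl group (C8–CHO bond) and resets the O7–H / O5–CH3 pattern, which leaves a 5,7-dioxygenated 3-benzylchromone.
2. The pyranone is then cut at C3–C4. C4 is a carbonyl carbon on ring A ortho to O1, and O1–C2–C3 plus the benzylic carbon is a hidden aryl propargyl ether, so the ring opens to a 2-(3-arylprop-2-ynyloxy)benzaldehyde whose aldehyde carbon becomes C4 with reversed polarity.
3. That aldehyde is cut at the alkyne–aryl bond, the O1–CH2 bond, the ring–CHO bond and the C–OH bond of a mirror-symmetric 3,5-dialkoxy-4-methylphenol made from 2-methylresorcinol. The symmetry fixes the regiochemistry of ring A.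
4. Forward: ring A is bought, the chain is joined oxygen first (propargyl) and aryl second, and the pyranone, the only ring made, closes in step 6. O5 and O7 are then told apart through the hydrogen bond of O5–H to C4=O, and C8 is formylated last.
5. Stereochemistry: the target has no stereocentre. The only stereo-element on the way, the E alkene of the transient benzylidene chromanone, comes from syn addition and is erased by the isomerisation.

Key step: step 6

Remark: chromone numbering (O1, C2, C3, C4, C4a, C5 to C8, C8a) is used for all bicyclic compounds. Propargyl bromide is taken as the commercial three-carbon unit.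

**Route**

Step 1
Reactants: 1 2-methylresorcinol
Product: 2 2-methyl-1,3-di(propan-2-yloxy)benzene
Conditions: 2-bromopropane (3 equiv), K2CO3 (3 equiv), DMF, 70 °C
Reagents that add atoms: 2-bromopropane, CC(C)Br
Why: Williamson ether synthesis on both phenols; the isopropyl ethers should be inert to the iridium, magnesium, palladium and carbene steps that follow and can later be removed by BCl3 without loss of a methyl ether.

Step 2
Reactants: 2 2-methyl-1,3-di(propan-2-yloxy)benzene
Product: 4 4-methyl-3,5-di(propan-2-yloxy)phenol, via arylboronic acid pinacol ester 3 (not isolated)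
Conditions: B2pin2 (1.0 equiv), [Ir(OMe)(cod)]2 (1.5 mol %), 4,4'-di-tert-butyl-2,2'-bipyridine (3 mol %), THF, 80 °C; then 30% H2O2, aq NaOH, 0 °C
Reagents that add atoms: bis(pinacolato)diboron, CC1(C)OB(OC1(C)C)B1OC(C)(C)C(C)(C)O1 (boron and pinacol of 3); hydrogen peroxide, OO (hydroxyl oxygen of 4)
Why: Iridium-catalysed C–H borylation is governed by sterics and should take the only ring C–H without an ortho substituent (para to the methyl group), and oxidation of the C–B bond in the same flask should give the mirror-symmetric phenol (one-pot borylation–oxidation).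

Step 3
Reactants: 4 4-methyl-3,5-di(propan-2-yloxy)phenol
Product: 5 6-hydroxy-3-methyl-2,4-di(propan-2-yloxy)benzaldehyde
Conditions: (CH2O)n (6 equiv), MgCl2 (2 equiv), Et3N (4 equiv), MeCN, reflux; 1 M HCl work-up
Reagents that add atoms: paraformaldehyde (as formaldehyde), C=O
Why: Magnesium-mediated ortho-formylation of phenols (Casnati–Skattebøl reaction) delivers formaldehyde within the magnesium phenoxide to an ortho carbon only, and since the two ortho carbons are equivalent and the para carbon carries the methyl group, a single salicylaldehyde can form.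

Step 4
Reactants: 5 6-hydroxy-3-methyl-2,4-di(propan-2-yloxy)benzaldehyde; 6 propargyl bromide (3-bromoprop-1-yne)
Product: 7 3-methyl-2,4-di(propan-2-yloxy)-6-(prop-2-yn-1-yloxy)benzaldehyde
Conditions: K2CO3 (1.5 equiv), DMF, rt
Reagents that add atoms: none
Why: Williamson O-alkylation (SN2) of the salicylaldehyde phenoxide with a reactive propargylic bromide, the only acidic site in 5.

Step 5
Reactants: 7 3-methyl-2,4-di(propan-2-yloxy)-6-(prop-2-yn-1-yloxy)benzaldehyde; 8 4-iodoanisole
Product: 9 6-{[3-(4-methoxyphenyl)prop-2-yn-1-yl]oxy}-3-methyl-2,4-di(propan-2-yloxy)benzaldehyde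
Conditions: PdCl2(PPh3)2 (2 mol %), CuI (4 mol %), Et3N, THF, rt, argon
Reagents that add atoms: none
Why: Sonogashira coupling of a terminal alkyne with an aryl iodide runs at room temperature and tolerates the aldehyde and the ethers.

Step 6
Reactants: 9 6-{[3-(4-methoxyphenyl)prop-2-yn-1-yl]oxy}-3-methyl-2,4-di(propan-2-yloxy)benzaldehyde
Product: 11 3-(4-methoxybenzyl)-6-methyl-5,7-di(propan-2-yloxy)-4H-chromen-4-one, via (E)-3-(4-methoxybenzylidene)chroman-4-one 10 (not isolated)
Conditions: 3-mesityl-5,6,7,8-tetrahydro-4H-cyclohepta[d][1,3]thiazol-3-ium perchlorate (10 mol %), K2CO3 (20 mol %), THF (0.1 M), 70 °C; then DBU (0.5 equiv), 70 °C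
Reagents that add atoms: none
Why: Deprotonation of the thiazolium salt gives the carbene, which adds to the aldehyde of 9 and after proton transfer forms the Breslow amino enol, an acyl anion equivalent at the future C4. This nucleophile adds across the tethered aryl alkyne in a concerted, Conia-ene-like syn hydroacylation that forms the C3–C4 bond and, after loss of the carbene, the (E)-benzylidene chromanone 10; DBU then moves the exocyclic double bond into the ring by deprotonation at C2 and reprotonation at the benzylic carbon, the 4-pyranone (a vinylogous ester) being the thermodynamic sink. The closest known reaction type is the carbene-catalysed intramolecular hydroacylation of unactivated alkynes in 2-(propargyloxy)benzaldehydes. The pyranone ring closes in the 6-exo-dig mode, because the three-atom O–CH2–C tether brings only the proximal alkyne carbon within reach, so 7-endo-dig closure is not expected. No stereocentre is formed, and the alkene geometry of 10, set by the syn addition, is erased in the isomerisation. The step needs ring closure to outrun benzoin and Stetter reactions between two molecules, which the two ortho-alkoxy groups flanking the aldehyde and moderate dilution should secure.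

Step 7
Reactants: 11 3-(4-methoxybenzyl)-6-methyl-5,7-di(propan-2-yloxy)-4H-chromen-4-one
Product: 12 5,7-dihydroxy-3-(4-methoxybenzyl)-6-methyl-4H-chromen-4-one
Conditions: BCl3 (1 M in CH2Cl2, 4 equiv), CH2Cl2, −78 °C to rt; then H2O
Reagents that add atoms: none
Why: BCl3 cleaves secondary alkyl aryl ethers (Lewis acid dealkylation through the ionising isopropyl–oxygen bond), helped at O5 by chelation to the C4 carbonyl, while the unchelated methyl ether of the anisole ring should survive at or below room temperature.

Step 8
Reactants: 12 5,7-dihydroxy-3-(4-methoxybenzyl)-6-methyl-4H-chromen-4-one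
Product: 13 5-hydroxy-7-(methoxymethoxy)-3-(4-methoxybenzyl)-6-methyl-4H-chromen-4-one
Conditions: MOMCl (1.1 equiv), iPr2NEt (1.5 equiv), THF/CH2Cl2, 0 °C to rt
Reagents that add atoms: chloromethyl methyl ether, COCCl
Why: Selective O-alkylation to the methoxymethyl ether: the 7-hydroxyl is the acidic, unchelated vinylogous acid, whereas the 5-hydroxyl is held in a hydrogen bond to the C4 carbonyl and should stay untouched with one equivalent of reagent.

Step 9
Reactants: 13 5-hydroxy-7-(methoxymethoxy)-3-(4-methoxybenzyl)-6-methyl-4H-chromen-4-one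
Product: 14 5-methoxy-7-(methoxymethoxy)-3-(4-methoxybenzyl)-6-methyl-4H-chromen-4-one
Conditions: MeI (5 equiv), K2CO3 (3 equiv), DMF, 50 °C
Reagents that add atoms: iodomethane, CI
Why: Williamson methylation; with O7 blocked the chelated 5-hydroxyl is the only acidic site and should react under forcing but standard conditions, the acetal being stable to base.

Step 10
Reactants: 14 5-methoxy-7-(methoxymethoxy)-3-(4-methoxybenzyl)-6-methyl-4H-chromen-4-one
Product: 15 7-hydroxy-5-methoxy-3-(4-methoxybenzyl)-6-methyl-4H-chromen-4-one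
Conditions: 3 M aq HCl, MeOH, 50 °C
Reagents that add atoms: none
Why: Acid-catalysed methanolysis of the methoxymethyl acetal frees the 7-hydroxyl, while aryl methyl ethers and the chromone are stable to dilute acid.

Step 11
Reactants: 15 7-hydroxy-5-methoxy-3-(4-methoxybenzyl)-6-methyl-4H-chromen-4-one
Product: 16 7-hydroxy-5-methoxy-3-(4-methoxybenzyl)-6-methyl-4-oxo-4H-chromene-8-carbaldehyde
Conditions: hexamethylenetetramine (4 equiv), AcOH, 100 °C; then 3 M aq HCl, 70 °C
Reagents that add atoms: hexamethylenetetramine, C1N2CN3CN1CN(C2)C3 (formyl carbon); water, O (formyl oxygen)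
Why: Duff formylation: the iminium ion from hexamethylenetetramine attacks ortho to the free phenol, and C8 is the only unsubstituted carbon of ring A (C6 carries the methyl group), acid hydrolysis then releasing the aldehyde; the non-phenolic anisole ring should not react in acetic acid.

**Compound list**

1 | 2-methylresorcinol (2-methylbenzene-1,3-diol) | Cc1c(O)cccc1O | starting material
2 | 2-methyl-1,3-di(propan-2-yloxy)benzene | Cc1c(OC(C)C)cccc1OC(C)C | intermediate
3 | 4,4,5,5-tetramethyl-2-[4-methyl-3,5-di(propan-2-yloxy)phenyl]-1,3,2-dioxaborolane (not isolated) | Cc1c(OC(C)C)cc(B2OC(C)(C)C(C)(C)O2)cc1OC(C)C | intermediate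
4 | 4-methyl-3,5-di(propan-2-yloxy)phenol | Cc1c(OC(C)C)cc(O)cc1OC(C)C | intermediate
5 | 6-hydroxy-3-methyl-2,4-di(propan-2-yloxy)benzaldehyde | O=Cc1c(O)cc(OC(C)C)c(C)c1OC(C)C | intermediate
6 | propargyl bromide (3-bromoprop-1-yne) | C#CCBr | starting material
7 | 3-methyl-2,4-di(propan-2-yloxy)-6-(prop-2-yn-1-yloxy)benzaldehyde | O=Cc1c(OCC#C)cc(OC(C)C)c(C)c1OC(C)C | intermediate
8 | 4-iodoanisole (1-iodo-4-methoxybenzene) | COc1ccc(I)cc1 | starting material
9 | 6-{[3-(4-methoxyphenyl)prop-2-yn-1-yl]oxy}-3-methyl-2,4-di(propan-2-yloxy)benzaldehyde | O=Cc1c(OCC#Cc2ccc(OC)cc2)cc(OC(C)C)c(C)c1OC(C)C | intermediate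
10 | (3E)-3-(4-methoxybenzylidene)-6-methyl-5,7-di(propan-2-yloxy)-2,3-dihydro-4H-chromen-4-one (not isolated) | O=C1/C(=C/c2ccc(OC)cc2)COc2cc(OC(C)C)c(C)c(OC(C)C)c12 | intermediate
11 | 3-(4-methoxybenzyl)-6-methyl-5,7-di(propan-2-yloxy)-4H-chromen-4-one | COc1ccc(Cc2coc3cc(OC(C)C)c(C)c(OC(C)C)c3c2=O)cc1 | intermediate
12 | 5,7-dihydroxy-3-(4-methoxybenzyl)-6-methyl-4H-chromen-4-one | COc1ccc(Cc2coc3cc(O)c(C)c(O)c3c2=O)cc1 | intermediate
13 | 5-hydroxy-7-(methoxymethoxy)-3-(4-methoxybenzyl)-6-methyl-4H-chromen-4-one | COCOc1cc2occ(Cc3ccc(OC)cc3)c(=O)c2c(O)c1C | intermediate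
14 | 5-methoxy-7-(methoxymethoxy)-3-(4-methoxybenzyl)-6-methyl-4H-chromen-4-one | COCOc1cc2occ(Cc3ccc(OC)cc3)c(=O)c2c(OC)c1C | intermediate
15 | 7-hydroxy-5-methoxy-3-(4-methoxybenzyl)-6-methyl-4H-chromen-4-one | COc1ccc(Cc2coc3cc(O)c(C)c(OC)c3c2=O)cc1 | intermediate
16 | 7-hydroxy-5-methoxy-3-(4-methoxybenzyl)-6-methyl-4-oxo-4H-chromene-8-carbaldehyde | COc1ccc(Cc2coc3c(C=O)c(O)c(C)c(OC)c3c2=O)cc1 | target

**Step count**

Total: 11 steps. Longest linear sequence: 11 steps, from 1 to 16; starting materials 6 and 8 enter directly in steps 4 and 5.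

**Steps most likely to fail**

Step 6. Carbene addition to the doubly ortho-substituted, electron-rich aldehyde may be slow. Intermolecular benzoin or Stetter-type addition to the enone of 10, or base-induced propargyl-to-allene isomerisation, could then overtake the ring closure. The fallback forms the same C3–C4 bond at the same aldehyde carbon with normal polarity; it sets out from 5 and rejoins at 11. Addition of 2-(4-methoxyphenyl)ethylmagnesium bromide (2.2 equiv, THF, 0 °C) to 5 should give the racemic diol 2-[1-hydroxy-3-(4-methoxyphenyl)propyl]-4-methyl-3,5-di(propan-2-yloxy)phenol F1. Oxidation of its benzylic alcohol with MnO2 (CH2Cl2, rt) should give the dihydrochalcone 1-[6-hydroxy-3-methyl-2,4-di(propan-2-yloxy)phenyl]-3-(4-methoxyphenyl)propan-1-one F2. Heating F2 with N,N-dimethylformamide dimethyl acetal (toluene, 110 °C) should form the enaminone (2E)-3-(dimethylamino)-1-[6-hydroxy-3-methyl-2,4-di(propan-2-yloxy)phenyl]-2-(4-methoxybenzyl)prop-2-en-1-one F3, which is not isolated and should close to 11 by attack of the phenol and loss of dimethylamine.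

Step 11. Electrophilic substitution on the weakly nucleophilic chromone phenol may stay incomplete, and attack on the anisole ring or decomposition in hot acid may compete. The fallback brings in the C8 carbon by a sigmatropic shift; it sets out from 15 and rejoins at 16. O-Allylation (allyl bromide, K2CO3, acetone, reflux) should give 5-methoxy-3-(4-methoxybenzyl)-6-methyl-7-(prop-2-en-1-yloxy)-4H-chromen-4-one F4. Claisen rearrangement (N,N-diethylaniline, 200 °C) can only go to C8, because C6 is blocked, and should give 7-hydroxy-5-methoxy-3-(4-methoxybenzyl)-6-methyl-8-(prop-2-en-1-yl)-4H-chromen-4-one F5. Alkene isomerisation with RuHCl(CO)(PPh3)3 (toluene, 80 °C) should give 7-hydroxy-5-methoxy-3-(4-methoxybenzyl)-6-methyl-8-[(1E)-prop-1-en-1-yl]-4H-chromen-4-one F6. Lemieux–Johnson cleavage (OsO4 cat., NaIO4, 2,6-lutidine, dioxane/H2O) should then release 16.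

Step 3. Attack at an ortho carbon flanked by an isopropoxy group may be slow, and condensation of the electron-rich phenol with formaldehyde to diarylmethanes could take over. The fallback reverses the order of alkylation and formylation; it sets out from 4 and rejoins at 7, bypassing 5. Alkylation of 4 with 6 (K2CO3, DMF, rt) should give 2-methyl-1,3-di(propan-2-yloxy)-5-(prop-2-yn-1-yloxy)benzene F7. Its two free ring carbons are equivalent and activated by three alkoxy groups, so Vilsmeier–Haack formylation (POCl3, DMF, 0 °C to rt; aq NaOAc) should give 7.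

**Further compounds**

F1 | step 6 | 2-[1-hydroxy-3-(4-methoxyphenyl)propyl]-4-methyl-3,5-di(propan-2-yloxy)phenol (racemic) | COc1ccc(CCC(O)c2c(O)cc(OC(C)C)c(C)c2OC(C)C)cc1
F2 | step 6 | 1-[6-hydroxy-3-methyl-2,4-di(propan-2-yloxy)phenyl]-3-(4-methoxyphenyl)propan-1-one | COc1ccc(CCC(=O)c2c(O)cc(OC(C)C)c(C)c2OC(C)C)cc1
F3 | step 6 | (2E)-3-(dimethylamino)-1-[6-hydroxy-3-methyl-2,4-di(propan-2-yloxy)phenyl]-2-(4-methoxybenzyl)prop-2-en-1-one | CN(C)/C=C(\Cc1ccc(OC)cc1)C(=O)c1c(O)cc(OC(C)C)c(C)c1OC(C)C
F4 | step 11 | 5-methoxy-3-(4-methoxybenzyl)-6-methyl-7-(prop-2-en-1-yloxy)-4H-chromen-4-one | COc1ccc(Cc2coc3cc(OCC=C)c(C)c(OC)c3c2=O)cc1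
F5 | step 11 | 7-hydroxy-5-methoxy-3-(4-methoxybenzyl)-6-methyl-8-(prop-2-en-1-yl)-4H-chromen-4-one | COc1ccc(Cc2coc3c(CC=C)c(O)c(C)c(OC)c3c2=O)cc1
F6 | step 11 | 7-hydroxy-5-methoxy-3-(4-methoxybenzyl)-6-methyl-8-[(1E)-prop-1-en-1-yl]-4H-chromen-4-one | COc1ccc(Cc2coc3c(/C=C/C)c(O)c(C)c(OC)c3c2=O)cc1
F7 | step 3 | 2-methyl-1,3-di(propan-2-yloxy)-5-(prop-2-yn-1-yloxy)benzene | Cc1c(OC(C)C)cc(OCC#C)cc1OC(C)C
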